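The data were computed from invented constants; noise was put on by code.

Late in both earlier runs the electrophile kept falling while target slowed: in epsilon, from 40.0 s to 60.0 s, target gained 1.5 percentage points and the electrophile lost 11 points. So I asked how fast that tail runs, and how far it reaches by 2.0 min.

| flask | electrophile | free base | protonated nucleophile | protic impurity | remark | time |
|---|---|---|---|---|---|---|
| epsilon | 0.20 M | 0.69 equiv | 0.80 equiv | 0.010 M | run made earlier |  |
| gamma | 0.20 M | 2.4 equiv | 0.80 equiv | 0.010 M | run made earlier |  |
| cedar | 0.20 M | 0.800 equiv | 0.800 equiv | 0.0100 M |  | 2.0 min |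
| alder | 0.20 M | 3.20 equiv | 0.800 equiv | 0.0100 M |  | 2.0 min |
| maple | 0.20 M | 1.60 equiv | 0.800 equiv | 0.0100 M |  | 2.0 min |

| run | time / s | electrophile / % | target / % |
|---|---|---|---|
| epsilon | 10.0 | 77.3 | 19.5 |
| epsilon | 15.0 | 71.7 | 22.9 |
| epsilon | 25.0 | 61.7 | 26.8 |
| epsilon | 40.0 | 50.7 | 31.1 |
| epsilon | 50.0 | 45.0 | 31.8 |
| epsilon | 60.0 | 39.9 | 32.6 |
| gamma | 10.0 | 74.7 | 21.5 |
| gamma | 15.0 | 66.7 | 27.0 |
| gamma | 25.0 | 54.4 | 33.9 |
| gamma | 30.0 | 49.2 | 36.3 |
| gamma | 40.0 | 39.7 | 40.4 |
| gamma | 50.0 | 32.5 | 42.7 |
| gamma | 60.0 | 26.3 | 43.7 |

(scatter of a reading: 0.3 percentage points)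

- part of the electrophile that has reacted at the end, cedar
- part of the electrophile that has reacted at the end, alder
- part of the electrophile that has reacted at the end, maple
- what raising the equivalents of free base from its lowest to its highest value here does to the part of the electrophile that has reacted (changes below 5 percentage points count as none) (no change / it falls / it rises)

- a reading or a percentage of target counts all its forms, free or not

I ranked the times, fastest first.

1. Start of epsilon: in the first 10.0 s the electrophile lost 23 points and target stood at 19.5 %. Read as a half-life, that is 26.9 s.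

2. Tail of gamma, with 2.4 equiv of free base: ln[electrophile] fell at 0.0206 s⁻¹. That gives the late half-life, the time the electrophile needs to fall by a factor of two at its last measured slope, a pseudo-first-order reading: 33.7 s. This is longer than the half-life read at the start of epsilon, a comparison across two runs with different free base.

3. Tail of epsilon, with 0.69 equiv of free base: the slope read 0.0120 s⁻¹, so the late half-life read 57.9 s, longer than gamma's.

4. The asked time: I ran each tail on from its last reading, epsilon's for cedar and gamma's for alder, though each flask holds more free base than its run. Cedar came to 80.6 % reacted and alder to 92.4 %. For maple, whose charge lies between, I took their mean, 86.5 %. The rise of 12 points exceeds the margin.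

The forecast, near mine but not equal, gave 82 % (73 % to 87 %) for cedar, 94 % (91 % to 97 %) for alder, 90 % (86 % to 93 %) for maple and "it rises", holding that “More base frees more nucleophile”.

The flasks gave 79.6 % for cedar, 94.1 % for alder and 87.3 % for maple: it rises, by 15 points.

    protic impurity + free base → quenched reagent (k = 2.60 L mol⁻¹ s⁻¹)
    electrophile + target → side product (k = 0.0780 L mol⁻¹ s⁻¹)
    crystals ⇌ target, rate k3*(cs3 - [target]) while solid is left; crystals form when [target] > cs3 (solubility = 0.110 M, k = 0.0580 s⁻¹)
    electrophile + nucleophile → acid set free + target (k = 2.90 L mol⁻¹ s⁻¹)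
    nucleophile + acid set free ⇌ protonated nucleophile, settled at all times (K = 320 L mol⁻¹)
    acid set free + free base ⇌ salt of the base (K = 2.60 × 10⁵ L mol⁻¹, k = 0.260 L mol⁻¹ s⁻¹)

Cedar's electrophile went from 39.0 % at 1.00 min to 20.4 % at 2.00 min, a half-life over that stretch of 64.2 s beside the 57.9 s read from epsilon. The neighbour is alder stopped at 30 s, where it held 45.4 % electrophile, 39.4 % target and 15.1 % side product. Carrying gamma's late half-life of 33.7 s forward from there to 2.0 min gave 7.13 % electrophile left, and alder at 2.00 min held 5.86 %.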